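Readings and results stem from a simulated flask for substances that don't exist, noise included.

If a flask loses substrate by one first-order step, the share left at a given time doesn't depend on the charge, so test that first.

| setting | noon | dawn | midnight |
|---|---|---|---|
| substrate | 80.0 mM | 240 mM | 20.0 mM |
| time |  |  | 120 min |

- noon run (time / min: [substrate] / mM): 17: 49.0; 34: 31.1; 51: 20.1; 69: 12.2; 86: 8.6; 100: 5.6; 120: 3.3
- dawn run (time / min: [substrate] / mM): 17: 142.0; 34: 85.9; 51: 55.3; 69: 32.8; 86: 21.1; 100: 15.1; 120: 8.1

(each reading ± 0.6 mM)

- Overall: substrate -> target.
- Constant volume, constant temperature.
- An order is taken over about fifteen percent of the charge, up and down.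

- order of the initial rate in [substrate], near the charge of the noon run, the rate being that where two percent of its substrate are target (one fixed amount of target, the same in the runs compared)
- substrate in the midnight run at 120 min, as a share of the substrate charged

Begin with the main step by itself. Define the loss constant between two readings Sa and Sb, taken a time Δt apart, as k = ln(Sa/Sb)/Δt. Over the whole noon run:

k = 0.0266 min⁻¹, so the midnight share would be 4.12%

Now add a second loss that grows with substrate. Compare the first interval of each run:

noon k = 0.0288 min⁻¹, dawn k = 0.0309 min⁻¹

The dawn k reads higher than the noon k, so reckon an order from the two: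

order of substrate loss = 1 + ln(dawn k/noon k)/ln(3.00) = 1.06

The midnight run starts low, so don't take k from high charges. Read it where the noon run stands at the midnight charge, from 20.1 mM to the end. Call this the tail constant k_t, an apparent first-order rate constant:

k_t = 0.0262 min⁻¹, so the midnight share is 4.32%

Treat that as a reading, since the scatter is 18.2% of the last noon value.

Then test whether the substrate already lost matters. Take stretches of equal length at nearly equal substrate, when the noon run has lost 48.9 mM and the dawn run 207 mM:

noon k = 0.0257 min⁻¹, dawn k = 0.0260 min⁻¹

They agree, so within the scatter of these readings the amount already lost doesn't show in k at this level.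

The forecast gave an order of 1.05 and 4%, “assuming the first-order behaviour continues down to 20 mM”.

The midnight run gives 4.07%, and the order of the rate of target formation is 0.97. Where two percent of the noon charge has become target, the dawn run makes target 2.9 times as fast as the noon run, 0.86 mM min⁻¹ against 0.29 mM min⁻¹.

    substrate → intermediate (0.02298 min⁻¹)
    intermediate → target (0.005208 min⁻¹)
    substrate → target (0.003570 min⁻¹)
    2 substrate → homo dimer (0.01116 M⁻¹ min⁻¹)

Carry k_t to the dawn run: from 21.1 mM at 86 min, it gives 8.66 mM at 120 min, against a reading of 8.1 mM, a gap of 0.560 mM, about the scatter.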